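**Plan**

- Retrosynthesis: the C2–Br and C3–Br bonds are traced back to carboxyl groups (ipso-bromodecarboxylation) and the C4–Br and C5–Br bonds to C–H. The pyrrole ring is then opened at C3–C4, the bond across from N1, and last at N1–C2.
- Enabling feature: in the pyrrole ring, N1 with its methyl group, C5 and C4 map onto (methylamino)acetaldehyde dimethyl acetal. C2–C3 map onto an alkyne diester whose ester groups make C3 the only nucleophilic carbon and later act as leaving groups for bromine.
- Forward order: N1–C2 by conjugate addition of the amine to the alkyne; the single ring (the pyrrole) by acid-mediated closure of C3–C4; ester hydrolysis; one fourfold bromination that installs every C–Br bond.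
- Stereochemistry: the target has no stereocentre and no stereogenic double bond. The enamine geometry and the transient C4 centre of the cyclisation intermediate disappear on aromatisation.

Key step: step 2

Assumption: the adduct 3 is drawn as the E isomer, although either geometry would cyclise; acids 6, 7 and 8 are drawn as free acids although they are present as sodium carboxylates in the bicarbonate medium of step 4.

**Route**

Step 1
Reactants: 1 (methylamino)acetaldehyde dimethyl acetal; 2 dimethyl acetylenedicarboxylate
Product: 3 dimethyl (E)-2-[(2,2-dimethoxyethyl)(methyl)amino]but-2-enedioate
Conditions: MeOH, 0 °C to rt (1 equiv each)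
Reagents that add atoms: none
Why: Conjugate (aza-Michael) addition of the secondary amine to the electron-poor alkyne should be fast and clean, since the resulting push–pull enamine is too deactivated to add a second alkyne; no stereocentre is formed.

Step 2
Reactants: 3 dimethyl (E)-2-[(2,2-dimethoxyethyl)(methyl)amino]but-2-enedioate
Product: 5 dimethyl 1-methyl-1H-pyrrole-2,3-dicarboxylate, via 4-methoxy-4,5-dihydropyrrole diester 4 (not isolated)
Conditions: CF3CO2H, dry CH2Cl2, 0 °C to rt
Reagents that add atoms: none
Why: Trifluoroacetic acid should ionise one methoxy group of the acetal in 3 to an oxocarbenium ion, the enamine carbon β to nitrogen (the future C3) attacks it to forge C3–C4, loss of the C3 proton gives methoxypyrroline 4, and acid-promoted loss of the second methanol through the nitrogen-stabilised allylic cation aromatises it to 5. The closest known reaction type is the acid-mediated cyclisation of enamino esters and enaminones built from aminoacetaldehyde acetals to pyrroles, an enamine counterpart of the Pomeranz–Fritsch closure. The single ring closes in a 5-exo-trig sense at the oxocarbenium carbon with the C2=C3 enamine bond inside the new ring (an enol-endo arrangement); this is geometrically demanding, yet established for this substrate class, because rotation about N1–C5 can bring the cation over the enamine π face and aromatisation makes the sequence irreversible. No stereocentre is retained: C4 of 4 is tetrahedral only transiently, and the enamine geometry is irrelevant because both C3 substituents stay outside the ring. The step needs chemoselectivity for intramolecular C-alkylation over acetal hydrolysis and intermolecular condensation, which anhydrous acid, moderate dilution and the 1,5-relationship between the one nucleophilic carbon and the cationic centre should secure; regiochemistry is fixed because nitrogen is fully substituted and C2 carries an ester.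

Step 3
Reactants: 5 dimethyl 1-methyl-1H-pyrrole-2,3-dicarboxylate
Product: 6 1-methyl-1H-pyrrole-2,3-dicarboxylic acid
Conditions: NaOH (4 equiv), MeOH/H2O, 65 °C; then aq. HCl to pH 2, 0 °C
Reagents that add atoms: sodium hydroxide NaOH, [Na+].[OH-]
Why: Saponification (base-mediated acyl substitution) should cleave both methyl esters, and acidification in the cold should precipitate the diacid without protodecarboxylation of the α-carboxyl group.

Step 4
Reactants: 6 1-methyl-1H-pyrrole-2,3-dicarboxylic acid
Product: 9 2,3,4,5-tetrabromo-1-methyl-1H-pyrrole, via 4,5-dibromo diacid 7 (not isolated), via 2,4,5-tribromo 3-acid 8 (not isolated)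
Conditions: Br2 (4.1 equiv), NaHCO3 (excess), H2O/CH2Cl2, 0 °C to rt, dark
Reagents that add atoms: bromine, BrBr
Why: Electrophilic aromatic bromination of the free C5 and C4 positions, followed by two ipso-bromodecarboxylations (halodecarboxylation, a known reaction of pyrrolecarboxylates in buffered aqueous halogen), should proceed α before β with irreversible loss of CO2 from each σ-complex, while the two-phase medium draws the neutral product away from the oxidant.

**Compound list**

1 | (methylamino)acetaldehyde dimethyl acetal (2,2-dimethoxy-N-methylethan-1-amine) | CNCC(OC)OC | starting material
2 | dimethyl acetylenedicarboxylate (dimethyl but-2-ynedioate) | COC(=O)C#CC(=O)OC | starting material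
3 | dimethyl (E)-2-[(2,2-dimethoxyethyl)(methyl)amino]but-2-enedioate | COC(=O)/C=C(/N(C)CC(OC)OC)C(=O)OC | intermediate
4 | dimethyl 4-methoxy-1-methyl-4,5-dihydro-1H-pyrrole-2,3-dicarboxylate (racemic, not isolated) | CN1CC(OC)C(C(=O)OC)=C1C(=O)OC | intermediate
5 | dimethyl 1-methyl-1H-pyrrole-2,3-dicarboxylate | COC(=O)c1ccn(C)c1C(=O)OC | intermediate
6 | 1-methyl-1H-pyrrole-2,3-dicarboxylic acid | Cn1ccc(C(=O)O)c1C(=O)O | intermediate
7 | 4,5-dibromo-1-methyl-1H-pyrrole-2,3-dicarboxylic acid (not isolated) | Cn1c(Br)c(Br)c(C(=O)O)c1C(=O)O | intermediate
8 | 2,4,5-tribromo-1-methyl-1H-pyrrole-3-carboxylic acid (not isolated) | Cn1c(Br)c(Br)c(C(=O)O)c1Br | intermediate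
9 | 2,3,4,5-tetrabromo-1-methyl-1H-pyrrole | Cn1c(Br)c(Br)c(Br)c1Br | target

**Step count**

Total steps: 4. Longest linear sequence: 4 steps (1 → 3 → 5 → 6 → 9).

**Steps most likely to fail**

Step 4. The second ipso-substitution, at the β-carboxylate, may stall once the ring carries three bromines. Prolonged contact with hypobromite may instead degrade the electron-rich ring oxidatively towards a maleimide. The fallback sets out from 6 and removes both carboxyl groups before any bromine is introduced. Heating 6 with Cu powder in quinoline at about 200 °C should bring about double protodecarboxylation, and the volatile 1-methyl-1H-pyrrole F1 is distilled from the mixture. F1 is then brominated at all four C–H positions with N-bromosuccinimide (4 equiv) in THF from −78 °C to rt, a plain electrophilic C–H bromination that no longer relies on ipso attack. The fallback comes back to the route at 9.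

Step 2. C-protonation of the enamine in trifluoroacetic acid may suppress its nucleophilicity, so that the ionised acetal is diverted into intermolecular condensation or, with adventitious water, into hydrolysis. The fallback sets out from 2 and builds the same pyrrole intermolecularly. Methylamine in MeOH at 0 °C adds to 2 to give dimethyl (Z)-2-(methylamino)but-2-enedioate F2. A Hantzsch pyrrole synthesis of F2 with aqueous chloroacetaldehyde and NaHCO3 in MeOH at 60 °C should then deliver the pyrrole diester. Either order of C-alkylation and N-condensation leads to the same product, because C4 and C5 are unsubstituted. The fallback comes back to the route at 5.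

Step 3. The α-carboxyl group may be lost by protodecarboxylation during acidification, hydrolysis of the vinylogous-carbamate ester at C3 may be slow, and a polar diacid may be recovered poorly from water. The fallback sets out from 5 and avoids the free acid altogether. Anhydrous nucleophilic ester cleavage with KOSiMe3 in THF at rt should precipitate dipotassium 1-methyl-1H-pyrrole-2,3-dicarboxylate F3, which is collected by filtration. F3 is brominated directly under the conditions of step 4, with KHCO3 in place of NaHCO3, passing through the potassium salts of 7 and 8. The fallback comes back to the route at 9.

**Further compounds**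

F1 | step 4 | 1-methyl-1H-pyrrole | Cn1cccc1
F2 | step 2 | dimethyl (Z)-2-(methylamino)but-2-enedioate | COC(=O)/C=C(\NC)C(=O)OC
F3 | step 3 | dipotassium 1-methyl-1H-pyrrole-2,3-dicarboxylate | Cn1ccc(C(=O)[O-])c1C(=O)[O-].[K+].[K+]
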